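In the north run at 30.0 h, 53.0% of the starting material had gone, and in the south-east run 74.0%, with more reagent in the second phase as the only difference.

all flasks: starting material 0.44 M
- north: reagent in the second phase 0.60 equiv; protic impurity 0.44 M; run made earlier
- south-east: reagent in the second phase 0.90 equiv; protic impurity 0.44 M; run made earlier
- flask: reagent in the second phase 1.20 equiv; protic impurity 0.440 M; time 30 h; volume of the second phase over the first 2.0

| run | time / h | target / % | crystals / % | starting material / % |
|---|---|---|---|---|
| north | 5.00 | 22 | 15 | 71 |
| north | 10.0 | 30 | 25 | 61 |
| north | 15.0 | 35 | 32 | 52 |
| north | 20.0 | 34 | 35 | 50 |
| north | 25.0 | 39 | 35 | 48 |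
| north | 30.0 | 33 | 34 | 47 |
| north | 40.0 | 35 | 30 | 46 |
| south-east | 5.00 | 33 | 29 | 63 |
| south-east | 10.0 | 45 | 40 | 46 |
| south-east | 15.0 | 48 | 45 | 37 |
| south-east | 20.0 | 48 | 50 | 31 |
| south-east | 25.0 | 51 | 51 | 27 |
| south-east | 30.0 | 54 | 48 | 26 |
| south-east | 40.0 | 54 | 49 | 20 |

(readings scatter by 1.5 percentage points)

- target is meant together with its product in the second phase and crystals
- in the second phase: reagent in the second phase, product in the second phase; everything else is in the first
- charges count per volume of the first phase; a concentration in a rate is the amount of a species over the volume of its own phase; every rate counts per litre of the first phase
- solid, in amounts per volume of the solution: crystals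
- the numbers in the tables scatter by 1.5 percentage points (one standard deviation)
- the earlier runs hold the two phases in the same ratio of volumes as the flask asked about

- how much target and product in the second phase and crystals together there is at 30 h, in percent of the starting material charged
- concentration of target in solution at 30 h, in percent of saturation

My first question was whether the loss followed conversion or time. The part of the starting material that had gone without becoming target read 20.0% in north and 20.0% in south-east, despite the different conversions. With crystals reading 48% in south-east, I took c(target) to be held near saturation and the loss to be zero-order. I named it the clock loss: the concentration that has left without becoming target by this time while crystals stand. Averaged over both runs, it came to 88.0 mM.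

My second question was how much starting material the flask would keep. The step from 0.60 equiv to 0.90 equiv multiplied the remainder by 0.553. One more equal step to 1.20 equiv gave 14.4%. Subtracting this remainder and the clock loss from the charge, I reckoned 65.6% for y, and I expected a solution near saturation.

The forecast gave 70% (62% to 77%) and 100% (96% to 110%), with y above my figure, saying “I expect about 90% conversion by 30 h”.

The flask gave 64.8% and 102%.

    reagent in the reaction phase ⇌ reagent in the second phase, rate k1*([reagent in the reaction phase] - [reagent in the second phase]/K1) per volume of the first phase (partition coefficient = 3.20, kL = 0.00490 s⁻¹)
    starting material + reagent in the reaction phase → target (k = 7.10 × 10⁻⁴ M⁻¹ s⁻¹)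
    target ⇌ product in the second phase, rate k3*([target] - [product in the second phase]/K3) per volume of the first phase (partition coefficient = 0.680, kL = 7.20 × 10⁻⁵ s⁻¹)
    target → decomposed product (k = 1.10 × 10⁻⁴ s⁻¹)
    reagent in the reaction phase + protic impurity → quenched reagent (k = 1.80 × 10⁻⁵ M⁻¹ s⁻¹)
    crystals ⇌ target, rate k6*(cs6 - [target]) while solid is left; crystals form when [target] > cs6 (solubility = 4.80 mM, k = 6.40 × 10⁻⁴ s⁻¹)

At 30.0 h the flask held 23.6% decomposed product and 11.6% starting material. My clock loss, 20.0% of the charge, was less than that decomposed product, while my remainder of 14.4% was more than the starting material found, so the two misses ran in opposite directions.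

In the neighbour with 0.11 M of starting material, the clock loss reckoned on that charge comes to 80.0%, but I had defined it for a flask in which crystals stand, so this figure is a test of that condition and no bound on target. The computed neighbour gave 8.52% at 30.0 h, with crystals at 0%, 49.9% decomposed product and 41.6% starting material left, so the 58.4% of starting material that had gone was less than the clock loss reckoned for it.

The data are calculated from invented constants; the scatter is artificial.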